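**Retrosynthetic overview**
- Feature: in the tridecane chain (C1 = benzylic CH2 on the benzene ring, C2 = acetoxy carbinol, C8 = free carbinol) C2 and C8 have the same spatial sense of oxygen / outer CH2 / inner chain. The labels are 2R and 8S only because the CIP priorities switch, so C1–C9 is a C2-symmetric 2,8-dioxygenated nonane capped by the aryl ring at C1 and a butyl group at C9.
- Disconnections: C1–aryl (aryl cuprate on a terminal oxirane) and C9–C10 (butyl cuprate on a terminal oxirane) lead back to C2-symmetric (R,R)-1,2:8,9-diepoxynonane.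
- The bis-epoxide comes from (2R,8R)-nonane-1,2,8,9-tetraol. Its two C–O bonds and both stereocentres are made in one operation by L-proline-catalysed double α-aminoxylation of nonanedial with two equivalents of nitrosobenzene.
- Ring order: the benzene ring (the only ring of the target) is bought; the two oxiranes are closed together in step 5 and opened one after the other in steps 6 and 9.

Key step: step 2

Remark: the target is (2R,8S)-8-hydroxy-1-(3-hydroxy-5-methoxyphenyl)tridecan-2-yl acetate, and this chain numbering is used throughout. The C2-symmetric and meso forms of the symmetric intermediates differ only at centres seven atoms apart and are not expected to separate on silica; any stereochemical upgrading is planned by recrystallisation of tetraol 6.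

**Step 1**
Reactants: 1 nonane-1,9-diol
Product: 2 nonanedial
Conditions: (COCl)2, DMSO, CH2Cl2, −78 °C; Et3N, −78 °C → rt; used crude at once
Reagents that add atoms: none
Why: Swern (activated-DMSO) oxidation converts both primary alcohols into aldehydes at low temperature without over-oxidation, and the air-sensitive dialdehyde is carried on directly.

**Step 2**
Reactants: 2 nonanedial; 3 nitrosobenzene
Product: 5 (2R,8R)-2,8-bis(anilinooxy)nonane-1,9-diol, via bis(anilinooxy)dialdehyde 4 (not isolated)
Conditions: PhNO (2.05 equiv in total, one per aldehyde terminus, added in portions), L-proline (40 mol%), MeCN, −20 °C; then MeOH, NaBH4, 0 °C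
Reagents that add atoms: nitrosobenzene (the second molar equivalent of compound 3, for the second terminus), O=Nc1ccccc1
Why: Each aldehyde terminus condenses with L-proline to an (E)-anti enamine whose carboxylic acid hydrogen-bonds to the basic nitroso nitrogen and so delivers the nitroso oxygen to the α-carbon, after which iminium hydrolysis releases the α-anilinooxy aldehyde and the catalyst (enamine-catalysed O-nitroso aldol, the proline α-aminoxylation of aldehydes); one molecule of nitrosobenzene is consumed at each terminus, two in all. No ring is closed: the C2–O and C8–O bonds form at two α-carbons separated by five methylene groups, which react independently. Both new stereocentres (C2 and C8, each R) are set by the catalyst alone through approach of PhNO to the enamine face syn to the carboxyl group, so the C2-symmetric R,R product is expected and residual facial error is channelled into the meso isomer and hardly into the enantiomer. The step needs O- over N-attack on nitrosobenzene, secured by protonation at nitrogen in the hydrogen-bonded transition state, and aminoxylation over aldol chemistry, secured by the high electrophilicity of PhNO at −20 °C and by the fact that intramolecular aldolisation of nonanedial would need an eight-membered ring. The configurationally labile dialdehyde 4 is reduced in the same flask by NaBH4 to the stable diol 5.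

**Step 3**
Reactants: 5 (2R,8R)-2,8-bis(anilinooxy)nonane-1,9-diol
Product: 6 (2R,8R)-nonane-1,2,8,9-tetraol
Conditions: H2 (1 atm), 10% Pd/C, MeOH, rt
Reagents that add atoms: none
Why: Catalytic hydrogenolysis cleaves the weak N–O bonds of the O-alkyl-N-arylhydroxylamines and releases both secondary hydroxyls without touching the C–O bonds at C2 and C8, so both centres keep their configuration.

**Step 4**
Reactants: 6 (2R,8R)-nonane-1,2,8,9-tetraol
Product: 7 (2R,8R)-2,8-dihydroxynonane-1,9-diyl bis(4-methylbenzenesulfonate)
Conditions: TsCl (2.1 equiv), Et3N, Bu2SnO (5 mol%), CH2Cl2–MeCN, 0 °C → rt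
Reagents that add atoms: 4-methylbenzenesulfonyl chloride (TsCl), Cc1ccc(cc1)S(Cl)(=O)=O
Why: Bu2SnO-catalysed regioselective sulfonylation (stannylene acetal activation) tosylates only the primary hydroxyl of each terminal 1,2-diol and leaves the stereogenic secondary carbinols untouched.

**Step 5**
Reactants: 7 (2R,8R)-2,8-dihydroxynonane-1,9-diyl bis(4-methylbenzenesulfonate)
Product: 8 (2R,2'R)-2,2'-(pentane-1,5-diyl)bis(oxirane) [(2R,8R)-1,2:8,9-diepoxynonane]
Conditions: K2CO3, MeOH, 0 °C → rt
Reagents that add atoms: none
Why: Intramolecular Williamson etherification (3-exo-tet attack of each secondary alkoxide on the adjacent primary tosylate) closes both oxiranes with retention at C2 and C8, because only the CH2 carbons undergo substitution.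

**Step 6**
Reactants: 8 (2R,2'R)-2,2'-(pentane-1,5-diyl)bis(oxirane)
Product: 9 (6S)-1-[(2R)-oxiran-2-yl]undecan-6-ol [(2R,8S)-1,2-epoxytridecan-8-ol]
Conditions: n-BuMgCl (0.7 equiv, slow addition), CuI (10 mol%), THF, −40 °C; recovered 8 recycled
Reagents that add atoms: n-butylmagnesium chloride, CCCC[Mg]Cl
Why: Copper-catalysed Grignard opening of a terminal epoxide proceeds by SN2 attack at the unsubstituted carbon C9, so C8 is untouched (its label changes from R to S only through the priority switch), and since the two oxiranes of 8 are homotopic the sub-stoichiometric reagent can give only one mono-adduct.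

**Step 7**
Reactants: 9 (6S)-1-[(2R)-oxiran-2-yl]undecan-6-ol
Product: 10 tert-butyl(dimethyl){[(6S)-1-[(2R)-oxiran-2-yl]undecan-6-yl]oxy}silane
Conditions: TBSCl, imidazole, DMF, rt
Reagents that add atoms: tert-butyldimethylsilyl chloride (TBSCl), CC(C)(C)[Si](C)(C)Cl
Why: Standard imidazole-mediated silylation masks the C8 hydroxyl so that only C2–OH will be free for the later acetylation, under conditions that leave the oxirane intact.

**Step 8**
Reactants: 11 3-bromo-5-methoxyphenol
Product: 12 (3-bromo-5-methoxyphenoxy)tri(propan-2-yl)silane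
Conditions: TIPSCl, imidazole, DMF, rt
Reagents that add atoms: triisopropylsilyl chloride (TIPSCl), CC(C)[Si](Cl)(C(C)C)C(C)C
Why: Silylation of the phenol removes the acidic proton ahead of Grignard formation, the bulky aryl silyl ether being stable to organomagnesium and cuprate reagents.

**Step 9**
Reactants: 12 (3-bromo-5-methoxyphenoxy)tri(propan-2-yl)silane; 10 tert-butyl(dimethyl){[(6S)-1-[(2R)-oxiran-2-yl]undecan-6-yl]oxy}silane
Product: 14 (2R,8S)-8-(tert-butyldimethylsilyloxy)-1-[3-methoxy-5-(triisopropylsilyloxy)phenyl]tridecan-2-ol, via aryl Grignard reagent 13 (not isolated)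
Conditions: 12, Mg, BrCH2CH2Br (cat.), THF, 50 °C; then CuI (15 mol%), 10, THF, −30 → 0 °C
Reagents that add atoms: none
Why: Magnesium insertion gives the aryl Grignard reagent, which under CuI catalysis opens the terminal epoxide by SN2 attack at the unsubstituted C1, forming the aryl–C1 bond and releasing C2–OH with its configuration unchanged.

**Step 10**
Reactants: 14 (2R,8S)-8-(tert-butyldimethylsilyloxy)-1-[3-methoxy-5-(triisopropylsilyloxy)phenyl]tridecan-2-ol
Product: 15 (2R,8S)-8-(tert-butyldimethylsilyloxy)-1-[3-methoxy-5-(triisopropylsilyloxy)phenyl]tridecan-2-yl acetate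
Conditions: Ac2O, pyridine, DMAP (cat.), CH2Cl2, rt
Reagents that add atoms: acetic anhydride, CC(=O)OC(C)=O
Why: DMAP-catalysed acylation of the only free hydroxyl installs the C2 acetate without affecting the silyl ethers or either stereocentre.

**Step 11**
Reactants: 15 (2R,8S)-8-(tert-butyldimethylsilyloxy)-1-[3-methoxy-5-(triisopropylsilyloxy)phenyl]tridecan-2-yl acetate
Product: 16 (2R,8S)-8-hydroxy-1-(3-hydroxy-5-methoxyphenyl)tridecan-2-yl acetate (target)
Conditions: TBAF, AcOH (1 equiv per fluoride), THF, 0 °C → rt
Reagents that add atoms: none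
Why: Fluoride-mediated desilylation with acetic-acid-buffered TBAF cleaves the aryl TIPS ether and the secondary TBS ether in one operation, the buffer suppressing alkoxide- or phenoxide-induced loss or transfer of the acetate.

**Compound list**
1 | nonane-1,9-diol | OCCCCCCCCCO | starting material
2 | nonanedial | O=CCCCCCCCC=O | intermediate
3 | nitrosobenzene | O=Nc1ccccc1 | starting material
4 | (2R,8R)-2,8-bis(anilinooxy)nonanedial | O=C[C@H](ONc1ccccc1)CCCCC[C@H](C=O)ONc1ccccc1 | intermediate (not isolated)
5 | (2R,8R)-2,8-bis(anilinooxy)nonane-1,9-diol | OC[C@H](ONc1ccccc1)CCCCC[C@H](CO)ONc1ccccc1 | intermediate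
6 | (2R,8R)-nonane-1,2,8,9-tetraol | OC[C@H](O)CCCCC[C@H](CO)O | intermediate
7 | (2R,8R)-2,8-dihydroxynonane-1,9-diyl bis(4-methylbenzenesulfonate) | Cc1ccc(cc1)S(=O)(=O)OC[C@H](O)CCCCC[C@H](COS(=O)(=O)c1ccc(C)cc1)O | intermediate
8 | (2R,2'R)-2,2'-(pentane-1,5-diyl)bis(oxirane) | C1[C@H](O1)CCCCC[C@H]1OC1 | intermediate
9 | (6S)-1-[(2R)-oxiran-2-yl]undecan-6-ol | CCCCC[C@H](O)CCCCC[C@H]1OC1 | intermediate
10 | tert-butyl(dimethyl){[(6S)-1-[(2R)-oxiran-2-yl]undecan-6-yl]oxy}silane | CCCCC[C@H](O[Si](C)(C)C(C)(C)C)CCCCC[C@H]1OC1 | intermediate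
11 | 3-bromo-5-methoxyphenol | COc1cc(O)cc(Br)c1 | starting material
12 | (3-bromo-5-methoxyphenoxy)tri(propan-2-yl)silane | COc1cc(Br)cc(O[Si](C(C)C)(C(C)C)C(C)C)c1 | intermediate
13 | [3-methoxy-5-(triisopropylsilyloxy)phenyl]magnesium bromide | COc1cc([Mg]Br)cc(O[Si](C(C)C)(C(C)C)C(C)C)c1 | intermediate (not isolated)
14 | (2R,8S)-8-(tert-butyldimethylsilyloxy)-1-[3-methoxy-5-(triisopropylsilyloxy)phenyl]tridecan-2-ol | CCCCC[C@H](O[Si](C)(C)C(C)(C)C)CCCCC[C@H](Cc1cc(OC)cc(O[Si](C(C)C)(C(C)C)C(C)C)c1)O | intermediate
15 | (2R,8S)-8-(tert-butyldimethylsilyloxy)-1-[3-methoxy-5-(triisopropylsilyloxy)phenyl]tridecan-2-yl acetate | CCCCC[C@H](O[Si](C)(C)C(C)(C)C)CCCCC[C@H](Cc1cc(OC)cc(O[Si](C(C)C)(C(C)C)C(C)C)c1)OC(C)=O | intermediate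
16 | (2R,8S)-8-hydroxy-1-(3-hydroxy-5-methoxyphenyl)tridecan-2-yl acetate | CCCCC[C@H](O)CCCCC[C@H](Cc1cc(O)cc(OC)c1)OC(C)=O | target

**Step count**
Total: 11 steps. Longest linear sequence: 10 steps (steps 1–7 and 9–11); step 8 is a one-step side branch.

**Steps most likely to fail**

1. Step 2 (double α-aminoxylation). What may go wrong: stalling after the first terminus has reacted, N-attack or self-condensation of nitrosobenzene, amine-catalysed aldol oligomerisation of the dialdehyde, and erosion of facial control at one terminus, which would load the material with the hard-to-remove meso isomer. Fallback: it sets out from nonanedial 2 and returns at bis-epoxide 8, replacing steps 2–5. Two-directional enamine-catalysed α-chlorination of 2 with N-chlorosuccinimide and the enantiomer of trans-2,5-diphenylpyrrolidine that delivers (S)-2-chloroaldehydes (CH2Cl2, 0 °C) should give (2S,8S)-2,8-dichlorononanedial F1. NaBH4 in MeOH in the same flask should give (2S,8S)-2,8-dichlorononane-1,9-diol F2. KOH in aqueous EtOH then closes both oxiranes by attack of the primary alkoxides on the secondary chlorides with inversion at C2 and C8, which should give 8.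

2. Step 6 (mono-opening of the bis-epoxide). What may go wrong: over-addition to the second, homotopic oxirane, which removes material irreversibly, and competing halohydrin formation by magnesium halide. Fallback: it sets out from tetraol 6 and returns at epoxy alcohol 9, with only one oxirane present at any time.
   - Equilibration of 6 with one equivalent of 2,2-dimethoxypropane and catalytic TsOH in DMF should give mono-acetonide (2R)-7-[(4R)-2,2-dimethyl-1,3-dioxolan-4-yl]heptane-1,2-diol F3. It forms beside unchanged 6 and bis-acetonide (4R,4'R)-4,4'-(pentane-1,5-diyl)bis(2,2-dimethyl-1,3-dioxolane) F4; these two are pooled and re-equilibrated under the same acid conditions, so nothing is lost.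
   - Selective tosylation of F3 (TsCl, Et3N, Bu2SnO cat.) should give (2R)-7-[(4R)-2,2-dimethyl-1,3-dioxolan-4-yl]-2-hydroxyheptyl 4-methylbenzenesulfonate F5, and K2CO3 in MeOH should close it to (4R)-2,2-dimethyl-4-{5-[(2R)-oxiran-2-yl]pentyl}-1,3-dioxolane F6.
   - Excess n-BuMgCl with catalytic CuI should open the single oxirane to (6S)-1-[(4R)-2,2-dimethyl-1,3-dioxolan-4-yl]undecan-6-ol F7, and aqueous AcOH should remove the acetonide to give (2R,8S)-tridecane-1,2,8-triol F8.
   - Tin-catalysed tosylation of the primary hydroxyl should give (2R,8S)-2,8-dihydroxytridecyl 4-methylbenzenesulfonate F9, and K2CO3 in MeOH should close it to 9.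

3. Step 9 (aryl cuprate opening). What may go wrong: sluggish magnesium insertion into the electron-rich aryl bromide with homocoupling, bromide opening of the oxirane by magnesium halide, and silyl transfer from the aryl ether to the new magnesium alkoxide. Fallback: it sets out from epoxide 10 and aryl bromide 12 and returns at alcohol 14 without any organomagnesium reagent. Nickel-catalysed cross-electrophile coupling with iodide co-catalysis (NiCl2(dme), 2,2'-bipyridine, NaI, Et3N·HCl, Mn powder, DMPU, rt) should open 10 in the flask at the terminal carbon to (2R,8S)-8-(tert-butyldimethylsilyloxy)-1-iodotridecan-2-ol F10. The primary C–I bond of this iodohydrin is then coupled with 12 at nickel to give 14 with C2 untouched.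

**Further compounds**
F1 | step 2 | (2S,8S)-2,8-dichlorononanedial | O=C[C@@H](Cl)CCCCC[C@@H](C=O)Cl
F2 | step 2 | (2S,8S)-2,8-dichlorononane-1,9-diol | OC[C@@H](Cl)CCCCC[C@@H](CO)Cl
F3 | step 6 | (2R)-7-[(4R)-2,2-dimethyl-1,3-dioxolan-4-yl]heptane-1,2-diol | OC[C@H](O)CCCCC[C@H]1OC(C)(C)OC1
F4 | step 6 | (4R,4'R)-4,4'-(pentane-1,5-diyl)bis(2,2-dimethyl-1,3-dioxolane) | CC1(C)OC[C@H](O1)CCCCC[C@H]1OC(C)(C)OC1
F5 | step 6 | (2R)-7-[(4R)-2,2-dimethyl-1,3-dioxolan-4-yl]-2-hydroxyheptyl 4-methylbenzenesulfonate | Cc1ccc(cc1)S(=O)(=O)OC[C@H](O)CCCCC[C@H]1OC(C)(C)OC1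
F6 | step 6 | (4R)-2,2-dimethyl-4-{5-[(2R)-oxiran-2-yl]pentyl}-1,3-dioxolane | C1[C@H](O1)CCCCC[C@H]1OC(C)(C)OC1
F7 | step 6 | (6S)-1-[(4R)-2,2-dimethyl-1,3-dioxolan-4-yl]undecan-6-ol | CCCCC[C@H](O)CCCCC[C@H]1OC(C)(C)OC1
F8 | step 6 | (2R,8S)-tridecane-1,2,8-triol | CCCCC[C@H](O)CCCCC[C@H](CO)O
F9 | step 6 | (2R,8S)-2,8-dihydroxytridecyl 4-methylbenzenesulfonate | CCCCC[C@H](O)CCCCC[C@H](COS(=O)(=O)c1ccc(C)cc1)O
F10 | step 9 | (2R,8S)-8-(tert-butyldimethylsilyloxy)-1-iodotridecan-2-ol | CCCCC[C@H](O[Si](C)(C)C(C)(C)C)CCCCC[C@H](CI)O
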